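**Plan**
- Retrosynthesis: the ring B quinone goes back to a 2,4,5-trimethoxyphenyl group, the 5-OH to a methyl ether and the C4 ketone to a carbinol. Then O1–C8a is cut (ring C), then C3–C4 (aldol), then the C8a–I bond and the formyl carbon on ring A.
- Enabling feature: O1 is an aryl alkyl ether oxygen that joins aromatic C8a of ring A to the benzylic stereocentre C2. The C2–O bond can therefore be carried in as a carbinol, and O1–C8a can be made last on an aryl iodide without touching C2.
- Forward: ring A iodoaldehyde (three steps); aldol with 2,4,5-trimethoxyacetophenone joins the C2–C3–C4 chain; oxidation and two reductions give the anti 1,3-diol; ring C closes by copper-mediated O-arylation; then C4 oxidation, 5-O-demethylation and ring B oxidation.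
- Stereochemistry: C2 (S) comes from catalyst-controlled transfer hydrogenation with the (S,S)-TsDPEN ruthenium catalyst. C4 is set anti to it by hydroxyl-directed reduction and is erased after ring closure.

Key step: step 8

Remark: the 1,3-diketone formed in step 5 is drawn as the diketo tautomer although it should be largely enolised; the transfer hydrogenation acts on the keto form.

**Step 1**
Reactants: 1 2,4-dimethoxy-3-methylbenzaldehyde
Product: 3 1,3-dimethoxy-2,4-dimethylbenzene, via benzylic alcohol 2 (not isolated)
Conditions: H2 (3 atm), 10% Pd/C, AcOH, rt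
Reagents that add atoms: none
Why: Catalytic hydrogenolysis: the electron-rich aryl aldehyde is hydrogenated on palladium to benzylic alcohol 2, whose activated benzylic C–O bond is then cleaved in acetic acid, so the formyl group ends as the second ring methyl group.

**Step 2**
Reactants: 3 1,3-dimethoxy-2,4-dimethylbenzene
Product: 5 2,4-dimethoxy-3,5-dimethylbenzaldehyde, via α-chloro ether 4 (not isolated)
Conditions: Cl2CHOMe, TiCl4, CH2Cl2, 0 °C; then H2O
Reagents that add atoms: dichloromethyl methyl ether, COC(Cl)Cl; water, O
Why: Rieche formylation (electrophilic aromatic substitution): the TiCl4-activated dichloromethyl methyl ether attacks the one ring position that is ortho to one methoxy group and para to the other, and water hydrolyses α-chloro ether 4 to the aldehyde.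

**Step 3**
Reactants: 5 2,4-dimethoxy-3,5-dimethylbenzaldehyde
Product: 9 2-iodo-4,6-dimethoxy-3,5-dimethylbenzaldehyde, via lithium α-amino alkoxide 6 (not isolated), via ortho-lithiated alkoxide 7 (not isolated), via iodinated alkoxide 8 (not isolated)
Conditions: LiN(Me)CH2CH2NMe2 (from Me2NCH2CH2NHMe and n-BuLi), THF, −20 °C; n-BuLi (3 equiv), −20 °C; I2, −78 °C to rt; 1 M HCl
Reagents that add atoms: iodine, II
Why: Comins directed ortho-metalation: the lithium amide masks the aldehyde as α-amino alkoxide 6, whose chelating diamine arm guides n-BuLi to the only ring hydrogen (ortho to the masked formyl group), iodine quenches aryllithium 7 and aqueous acid releases the aldehyde from 8.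

**Step 4**
Reactants: 10 1-(2,4,5-trimethoxyphenyl)ethan-1-one (2,4,5-trimethoxyacetophenone); 9 2-iodo-4,6-dimethoxy-3,5-dimethylbenzaldehyde
Product: 12 rac-3-hydroxy-3-(2-iodo-4,6-dimethoxy-3,5-dimethylphenyl)-1-(2,4,5-trimethoxyphenyl)propan-1-one, via lithium enolate 11 (not isolated)
Conditions: LiN(iPr)2, THF, −78 °C; then 9, −78 °C; AcOH quench at −78 °C
Reagents that add atoms: none
Why: Directed (crossed) aldol addition: the kinetic lithium enolate 11 of the methyl ketone adds to the non-enolisable aldehyde at −78 °C and the cold acidic quench prevents retro-aldol cleavage, the carbinol being formed racemic on purpose because step 5 removes it.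

**Step 5**
Reactants: 12 rac-3-hydroxy-3-(2-iodo-4,6-dimethoxy-3,5-dimethylphenyl)-1-(2,4,5-trimethoxyphenyl)propan-1-one
Product: 13 1-(2-iodo-4,6-dimethoxy-3,5-dimethylphenyl)-3-(2,4,5-trimethoxyphenyl)propane-1,3-dione
Conditions: IBX (2-iodoxybenzoic acid, 3 equiv), EtOAc, 77 °C
Reagents that add atoms: none
Why: IBX oxidation of a β-hydroxy ketone to the 1,3-diketone, a mild alcohol oxidation that stops at the diketone and leaves the aryl iodide and the electron-rich rings alone.

**Step 6**
Reactants: 13 1-(2-iodo-4,6-dimethoxy-3,5-dimethylphenyl)-3-(2,4,5-trimethoxyphenyl)propane-1,3-dione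
Product: 14 (3S)-3-hydroxy-1-(2-iodo-4,6-dimethoxy-3,5-dimethylphenyl)-3-(2,4,5-trimethoxyphenyl)propan-1-one
Conditions: RuCl(p-cymene)[(S,S)-TsDPEN] (2 mol%), HCO2H/Et3N (5:2), EtOAc, 30 °C
Reagents that add atoms: none
Why: Noyori–Ikariya asymmetric transfer hydrogenation: the ruthenium hydride of the (S,S)-TsDPEN complex passes hydride and proton through its six-membered outer-sphere transition state to the accessible ring B aryl ketone, the aryl–cymene CH/π contact fixing the face so that the new carbinol should be S, while the ring A carbonyl, twisted between iodine and methoxy, is too shielded to react.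

**Step 7**
Reactants: 14 (3S)-3-hydroxy-1-(2-iodo-4,6-dimethoxy-3,5-dimethylphenyl)-3-(2,4,5-trimethoxyphenyl)propan-1-one
Product: 15 (1S,3S)-1-(2-iodo-4,6-dimethoxy-3,5-dimethylphenyl)-3-(2,4,5-trimethoxyphenyl)propane-1,3-diol
Conditions: Me4NBH(OAc)3, MeCN/AcOH (1:1), −20 °C
Reagents that add atoms: none
Why: Evans–Saksena hydroxyl-directed reduction: the ring B hydroxyl exchanges onto boron and the hydride is delivered intramolecularly through a chair transition state, which should set the new ring A carbinol anti to the existing one (1S,3S).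

**Step 8**
Reactants: 15 (1S,3S)-1-(2-iodo-4,6-dimethoxy-3,5-dimethylphenyl)-3-(2,4,5-trimethoxyphenyl)propane-1,3-diol
Product: 16 (2S,4S)-5,7-dimethoxy-6,8-dimethyl-2-(2,4,5-trimethoxyphenyl)chroman-4-ol
Conditions: CuI (10 mol%), 1,10-phenanthroline (20 mol%), Cs2CO3 (2 equiv), degassed toluene, 110 °C
Reagents that add atoms: none
Why: Cs2CO3 converts the ring B carbinol of 15 (the future C2 hydroxyl) into its alkoxide, which binds phenanthroline-ligated monovalent copper; the copper alkoxide activates the neighbouring C–I bond (oxidative addition to a trivalent copper aryl alkoxide) and C–O reductive elimination forms O1–C8a. The closest known reaction type is the CuI-catalysed intramolecular Ullmann etherification of secondary benzylic alcohols tethered to ortho-haloarenes, as used for enantioenriched flavans. Ring C (the dihydropyran ring) closes in a six-membered exo mode at an sp2 carbon, the iodide leaving from outside the new ring. No stereocentre is created: the carbinol C–O bond that becomes C2–O1 is never broken, so the S configuration from step 6 is carried over with retention and C4 stays S as a spectator. The step needs chemoselectivity between the two hydroxyls and against alcohol oxidation or elimination: only the ring B hydroxyl can reach C8a in a six-membered ring (the other would give a four-membered ring), copper alkoxides do not readily lose a β-hydride as palladium alkoxides do, degassing prevents copper-mediated aerobic oxidation, and with C4 at the alcohol level there is no β-hydroxy ketone that could undergo retro-aldol cleavage or dehydration under carbonate base.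

**Step 9**
Reactants: 16 (2S,4S)-5,7-dimethoxy-6,8-dimethyl-2-(2,4,5-trimethoxyphenyl)chroman-4-ol
Product: 17 (2S)-5,7-dimethoxy-6,8-dimethyl-2-(2,4,5-trimethoxyphenyl)chroman-4-one
Conditions: Dess–Martin periodinane, CH2Cl2, 0 °C to rt
Reagents that add atoms: none
Why: Dess–Martin oxidation of the secondary benzylic C4 alcohol to the chromanone under near-neutral conditions that do not open the β-aryloxy ketone, so C2 keeps its configuration and the now superfluous C4 stereocentre is erased.

**Step 10**
Reactants: 17 (2S)-5,7-dimethoxy-6,8-dimethyl-2-(2,4,5-trimethoxyphenyl)chroman-4-one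
Product: 19 (2S)-5-hydroxy-7-methoxy-6,8-dimethyl-2-(2,4,5-trimethoxyphenyl)chroman-4-one, via dichloroboryl chelate 18 (not isolated)
Conditions: BCl3 (1.2 equiv), CH2Cl2, −78 to 0 °C; then H2O
Reagents that add atoms: none
Why: Chelation-controlled Lewis acid ether cleavage: BCl3 bridges the C4 carbonyl oxygen and the peri 5-methoxy oxygen in a six-membered chelate and chloride removes only that methyl group (chelate 18), the four other methyl ethers having no neighbouring carbonyl, and the low temperature guards the C2–O1 bond.

**Step 11**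
Reactants: 19 (2S)-5-hydroxy-7-methoxy-6,8-dimethyl-2-(2,4,5-trimethoxyphenyl)chroman-4-one
Product: 20 (2S)-5-hydroxy-7-methoxy-2-(4-methoxy-3,6-dioxocyclohexa-1,4-dien-1-yl)-6,8-dimethylchroman-4-one
Conditions: (NH4)2Ce(NO3)6 (2.5 equiv), MeCN/H2O, 0 °C
Reagents that add atoms: water, O
Why: Oxidative demethylation with (NH4)2Ce(NO3)6: single-electron oxidation of the 1,2,4-trimethoxyarene of ring B, attack of water at the para-related C2' and C5' positions and loss of two molecules of methanol should give the 2-methoxy-1,4-benzoquinone, whereas ring A is acyl-deactivated, fully substituted and has no para-related oxygen pair.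

**Compound list**
1 | 2,4-dimethoxy-3-methylbenzaldehyde | O=Cc1ccc(OC)c(C)c1OC | starting material
2 | (2,4-dimethoxy-3-methylphenyl)methanol | OCc1ccc(OC)c(C)c1OC | intermediate
3 | 1,3-dimethoxy-2,4-dimethylbenzene | Cc1ccc(OC)c(C)c1OC | intermediate
4 | 1-[chloro(methoxy)methyl]-2,4-dimethoxy-3,5-dimethylbenzene | COC(Cl)c1cc(C)c(OC)c(C)c1OC | intermediate
5 | 2,4-dimethoxy-3,5-dimethylbenzaldehyde | O=Cc1cc(C)c(OC)c(C)c1OC | intermediate
6 | lithium {[2-(dimethylamino)ethyl](methyl)amino}(2,4-dimethoxy-3,5-dimethylphenyl)methanolate | [Li]OC(N(C)CCN(C)C)c1cc(C)c(OC)c(C)c1OC | intermediate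
7 | 6-lithio derivative of 6 (aryllithium ortho to the masked formyl group) | [Li]OC(N(C)CCN(C)C)c1c([Li])c(C)c(OC)c(C)c1OC | intermediate
8 | lithium {[2-(dimethylamino)ethyl](methyl)amino}(2-iodo-4,6-dimethoxy-3,5-dimethylphenyl)methanolate | [Li]OC(N(C)CCN(C)C)c1c(I)c(C)c(OC)c(C)c1OC | intermediate
9 | 2-iodo-4,6-dimethoxy-3,5-dimethylbenzaldehyde | O=Cc1c(I)c(C)c(OC)c(C)c1OC | intermediate
10 | 1-(2,4,5-trimethoxyphenyl)ethan-1-one | CC(=O)c1cc(OC)c(OC)cc1OC | starting material
11 | lithium 1-(2,4,5-trimethoxyphenyl)ethen-1-olate | [Li]OC(=C)c1cc(OC)c(OC)cc1OC | intermediate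
12 | rac-3-hydroxy-3-(2-iodo-4,6-dimethoxy-3,5-dimethylphenyl)-1-(2,4,5-trimethoxyphenyl)propan-1-one (racemic) | COc1cc(OC)c(OC)cc1C(=O)CC(O)c1c(I)c(C)c(OC)c(C)c1OC | intermediate
13 | 1-(2-iodo-4,6-dimethoxy-3,5-dimethylphenyl)-3-(2,4,5-trimethoxyphenyl)propane-1,3-dione | COc1cc(OC)c(OC)cc1C(=O)CC(=O)c1c(I)c(C)c(OC)c(C)c1OC | intermediate
14 | (3S)-3-hydroxy-1-(2-iodo-4,6-dimethoxy-3,5-dimethylphenyl)-3-(2,4,5-trimethoxyphenyl)propan-1-one | COc1cc(OC)c(OC)cc1[C@@H](O)CC(=O)c1c(I)c(C)c(OC)c(C)c1OC | intermediate
15 | (1S,3S)-1-(2-iodo-4,6-dimethoxy-3,5-dimethylphenyl)-3-(2,4,5-trimethoxyphenyl)propane-1,3-diol | COc1cc(OC)c(OC)cc1[C@@H](O)C[C@H](O)c1c(I)c(C)c(OC)c(C)c1OC | intermediate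
16 | (2S,4S)-5,7-dimethoxy-6,8-dimethyl-2-(2,4,5-trimethoxyphenyl)chroman-4-ol | COc1cc(OC)c(OC)cc1[C@@H]1C[C@H](O)c2c(OC)c(C)c(OC)c(C)c2O1 | intermediate
17 | (2S)-5,7-dimethoxy-6,8-dimethyl-2-(2,4,5-trimethoxyphenyl)chroman-4-one | COc1cc(OC)c(OC)cc1[C@@H]1CC(=O)c2c(OC)c(C)c(OC)c(C)c2O1 | intermediate
18 | (2S)-5-(dichloroboryloxy)-7-methoxy-6,8-dimethyl-2-(2,4,5-trimethoxyphenyl)chroman-4-one | COc1cc(OC)c(OC)cc1[C@@H]1CC(=O)c2c(OB(Cl)Cl)c(C)c(OC)c(C)c2O1 | intermediate
19 | (2S)-5-hydroxy-7-methoxy-6,8-dimethyl-2-(2,4,5-trimethoxyphenyl)chroman-4-one | COc1cc(OC)c(OC)cc1[C@@H]1CC(=O)c2c(O)c(C)c(OC)c(C)c2O1 | intermediate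
20 | (2S)-5-hydroxy-7-methoxy-2-(4-methoxy-3,6-dioxocyclohexa-1,4-dien-1-yl)-6,8-dimethylchroman-4-one | COC1=CC(=O)C([C@@H]2CC(=O)c3c(O)c(C)c(OC)c(C)c3O2)=CC1=O | target

**Step count and risks**
Total step count: 11. Longest linear sequence: 11 steps (1 to 20); ketone 10 is bought.

Steps most likely to fail:

1. Step 3 (directed ortho-iodination). Metalation may go to the benzylic methyl groups next to the methoxy groups (lateral lithiation) instead of the ring C–H, or may stall, so that iodine is delivered to the wrong carbon or not at all. The fallback sets out from 5 and comes back at 9. Pinnick oxidation (NaClO2, NaH2PO4, 2-methyl-2-butene, t-BuOH/H2O) would give 2,4-dimethoxy-3,5-dimethylbenzoic acid F1. Carboxylate-directed C–H iodination at the only free ring position (Pd(OAc)2, PhI(OAc)2, I2, DMF) would then give 2-iodo-4,6-dimethoxy-3,5-dimethylbenzoic acid F2. Reduction with BH3·THF would lead to (2-iodo-4,6-dimethoxy-3,5-dimethylphenyl)methanol F3, and MnO2 in CH2Cl2 would return aldehyde 9.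

2. Step 6 (transfer hydrogenation of the diketone). Hydrogen transfer may stall because the enolised diketone binds ruthenium as a diketonate, the facial selectivity may erode, or the electron-rich benzylic carbinol may dehydrate in the formic acid medium. The fallback sets out from 12 and comes back at 15, bypassing 13 and 14. Racemic 12 would be reduced directly with RuCl(p-cymene)[(S,S)-TsDPEN] and HCO2H/Et3N. The catalyst should set the ring B carbinol S in both enantiomers, giving 15 together with its epimer at the ring A carbinol, (1R,3S)-1-(2-iodo-4,6-dimethoxy-3,5-dimethylphenyl)-3-(2,4,5-trimethoxyphenyl)propane-1,3-diol F4. F4 would be removed by chromatography before step 8.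

3. Step 8 (ring closure). Activation of the C–I bond flanked by two ortho substituents may be slow, so that proto-deiodination or copper-mediated dehydrogenation of the carbinols takes over. The fallback sets out from 15 and comes back at 16. It changes metal and mechanism to a palladium-catalysed intramolecular C–O coupling (Pd(OAc)2, 2-(di-tert-butylphosphino)-1,1'-binaphthyl, Cs2CO3, toluene, 70 °C). Oxidative addition of zerovalent palladium into the C–I bond is followed by alkoxide binding and C–O reductive elimination, which the bulky phosphine should favour over β-hydride loss. The same bond is formed and no further compound F0 arises.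

**Further compounds**
F1 | step 3 | 2,4-dimethoxy-3,5-dimethylbenzoic acid | OC(=O)c1cc(C)c(OC)c(C)c1OC
F2 | step 3 | 2-iodo-4,6-dimethoxy-3,5-dimethylbenzoic acid | OC(=O)c1c(I)c(C)c(OC)c(C)c1OC
F3 | step 3 | (2-iodo-4,6-dimethoxy-3,5-dimethylphenyl)methanol | OCc1c(I)c(C)c(OC)c(C)c1OC
F4 | step 6 | (1R,3S)-1-(2-iodo-4,6-dimethoxy-3,5-dimethylphenyl)-3-(2,4,5-trimethoxyphenyl)propane-1,3-diol | COc1cc(OC)c(OC)cc1[C@@H](O)C[C@@H](O)c1c(I)c(C)c(OC)c(C)c1OC
F0 | step 8 | none | none
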